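## Retrosynthetic overview
1. GA49 ⇐ 12-ketone. The α face of C12 is blocked by C10 and by H-14, so hydride enters from the β face and gives the axial 12α-OH.
2. The 12-ketone ⇐ ring D opened and re-closed. The C13–C16 bond is re-made last by 5-exo-dig cyclisation of a C13 radical onto a C8-propargyl group.
3. The C12 oxygen ⇐ Rubottom oxidation of the 13,16-seco C13 ketone. That ketone ⇐ ozonolysis, glycol cleavage and Ohira–Bestmann homologation of the 13-hydroxy-16-ene unit (the 13-OH is the handle and is lost).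
4. The 2β,3β-diol ⇐ OsO4 on a 2-ene (GA5 type) ⇐ SN2' chlorination and tin hydride reduction of GA3.
5. Ring order: rings A, B, C and the lactone are bought with GA3. Ring D is opened in step 7 and re-formed in step 12.

Assumption: gibberellic acid (GA3), a bulk fermentation product sold by all major suppliers, counts as a commercially available starting material, so this is a relay synthesis.

C4, C5, C6, C8, C9 and C10 come unchanged from GA3. C2 and C3 are set in step 4, C13 is re-set in step 12, and C12 is set in step 15.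

## Route

Step 1
Reactants: 1 gibberellic acid (GA3)
Product: 2 GA3 2-(trimethylsilyl)ethyl (TMSE) ester
Conditions: TMSCH2CH2OH (5 equiv), DCC, DMAP (cat.), CH2Cl2, 0 °C → rt
Reagents that add atoms: 2-(trimethylsilyl)ethanol C[Si](C)(C)CCO
Why: Steglich esterification masks the C7 acid as a base- and hydride-stable, fluoride-labile ester and touches no stereocentre.

Step 2
Reactants: 2 GA3 TMSE ester
Product: 3 1β-chloro-GA5 TMSE ester
Conditions: PPh3, CCl4, MeCN, 60 °C
Reagents that add atoms: carbon tetrachloride ClC(Cl)(Cl)Cl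
Why: In this Appel activation C3 is neopentyl and roofed by the α-lactone, so chloride enters at C1 from the β face with allylic shift (SN2'), which moves the alkene to C2=C3; the bridgehead 13-OH is inert.

Step 3
Reactants: 3 1β-chloro-GA5 TMSE ester
Product: 4 GA5 TMSE ester
Conditions: Bu3SnH, AIBN (cat.), PhH, 80 °C
Reagents that add atoms: none
Why: In this radical dehalogenation the allyl radical takes hydrogen at the less hindered C1, so the 2-ene is kept and the C1 centre is erased.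

Step 4
Reactants: 4 GA5 TMSE ester
Product: 5 GA8 TMSE ester
Conditions: OsO4 (2 mol %), NMO (1.05 equiv), acetone–H2O, 0 °C
Reagents that add atoms: osmium tetroxide (catalytic oxygen carrier) O=[Os](=O)(=O)=O; N-methylmorpholine N-oxide C[N+]1([O-])CCOCC1; water O
Why: Upjohn syn-dihydroxylation attacks the cis-2-ene on the β face (the α face is covered by the lactone bridge) faster than the 16-ene next to the C13 carbinol, and this sets 2β-OH and 3β-OH.

Step 5
Reactants: 5 GA8 TMSE ester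
Product: 6 GA8 TMSE ester 2β,3β-acetonide
Conditions: Me2C(OMe)2, PPTS (cat.), CH2Cl2, rt
Reagents that add atoms: 2,2-dimethoxypropane COC(C)(C)OC
Why: Transacetalisation closes a dioxolane only on the cis-2β,3β-diol, which shields it from glycol cleavage and blocks retro-aldol epimerisation at C3.

Step 6
Reactants: 6 GA8 TMSE ester 2β,3β-acetonide
Product: 8 17-nor-13,16β-diol of the GA8 acetonide TMSE ester, via 16-norketone 7 (not isolated)
Conditions: O3, CH2Cl2–MeOH, −78 °C; then NaBH4, −78 → 0 °C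
Reagents that add atoms: ozone [O-][O+]=O
Why: Ozonolysis removes C17, and borohydride then adds to the α-ketol from the open exo face to give the endo 16β-OH, a centre that is destroyed in the next step.

Step 7
Reactants: 8 17-nor-13,16β-diol
Product: 9 13,16-seco-17-nor keto aldehyde
Conditions: Pb(OAc)4, CH2Cl2, 0 °C
Reagents that add atoms: none
Why: Criegee glycol cleavage opens ring D to a C13 cyclohexanone and a C8–CH2–CHO arm; lead tetraacetate tolerates the wide O–C–C–O angle of this rigid diol.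

Step 8
Reactants: 9 13,16-seco-17-nor keto aldehyde
Product: 10 13,16-seco keto alkyne
Conditions: MeCOC(N2)P(O)(OMe)2, K2CO3, MeOH, 0 °C → rt
Reagents that add atoms: Ohira–Bestmann reagent COP(=O)(OC)C(=[N+]=[N-])C(C)=O
Why: Ohira–Bestmann (Seyferth–Gilbert) homologation turns only the aldehyde into the terminal alkyne, which returns C17; the ketone does not react and the aldol to a strained bicyclo[2.2.2]octane is reversible.

Step 9
Reactants: 10 13,16-seco keto alkyne
Product: 12 12β-triethylsilyloxy 13-ketone, via TES enol ether 11 (not isolated)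
Conditions: LiHMDS, Et3SiCl, THF, −78 °C; then mCPBA, CH2Cl2, −20 °C
Reagents that add atoms: chlorotriethylsilane CC[Si](Cl)(CC)CC; mCPBA OOC(=O)c1cccc(Cl)c1
Why: In this Rubottom oxidation kinetic deprotonation avoids the neopentyl C14 and gives the Δ12 enol ether, the peracid attacks the β face away from the axial C10, and silyl migration gives the equatorial α-silyloxy ketone; the 12β centre is corrected in steps 14 and 15.

Step 10
Reactants: 12 12β-triethylsilyloxy 13-ketone
Product: 13 12β-triethylsilyloxy 13β-alcohol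
Conditions: NaBH4, MeOH–THF, −20 °C
Reagents that add atoms: none
Why: In this chemoselective ketone reduction the axial propargyl arm blocks the β face, so hydride enters from the α face to give the 13β-alcohol; either epimer would serve because C13 becomes a radical.

Step 11
Reactants: 13 12β-triethylsilyloxy 13β-alcohol
Product: 14 13β-O-(imidazol-1-ylthiocarbonyl) derivative
Conditions: Im2C=S, DMAP (cat.), PhMe, 80 °C
Reagents that add atoms: 1,1'-thiocarbonyldiimidazole S=C(n1ccnc1)n1ccnc1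
Why: Barton–McCombie activation under neutral conditions avoids silyl migration and acylates the only free hydroxyl.

Step 12
Reactants: 14 13β-O-(imidazol-1-ylthiocarbonyl) derivative
Product: 15 12-epi-GA49 12-O-TES ether 2,3-acetonide TMSE ester
Conditions: Bu3SnH (syringe pump), AIBN (cat.), PhH (5 mM), 80 °C
Reagents that add atoms: none
Why: Barton–McCombie fragmentation gives the C13 radical, which adds 5-exo-dig to the 1,3-diaxial propargyl arm, and the vinyl radical takes hydrogen to give the 16-methylene; the tether reaches C13 only from the β face, so C13 gets the natural bicyclo[3.2.1]octane configuration.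

Step 13
Reactants: 15 12-epi-GA49 12-O-TES ether 2,3-acetonide TMSE ester
Product: 16 12-epi-GA49 2,3-acetonide
Conditions: TBAF (3 equiv), THF, rt; dil. HCl work-up
Reagents that add atoms: none
Why: Fluoride cleaves the Si–O bond and triggers β-elimination of the TMSE ester in one operation; the lactone, the acetonide and the alkene are inert.

Step 14
Reactants: 16 12-epi-GA49 2,3-acetonide
Product: 17 12-oxo-GA34 2,3-acetonide
Conditions: Dess–Martin periodinane, CH2Cl2, rt
Reagents that add atoms: none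
Why: Dess–Martin oxidation converts the only free, equatorial alcohol; the β,γ-enone cannot conjugate because C13 is a bridgehead.

Step 15
Reactants: 17 12-oxo-GA34 2,3-acetonide
Product: 18 GA49 2,3-acetonide
Conditions: NaBH4 (excess), MeOH, 0 °C; aq. acid work-up
Reagents that add atoms: none
Why: In this substrate-controlled hydride reduction the α face of C12 is closed by the syn-axial C10 and by H-14, so hydride comes from the β face and sets the axial 12α-OH.

Step 16
Reactants: 18 GA49 2,3-acetonide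
Product: 19 GA49
Conditions: AcOH–H2O (4:1), 45 °C
Reagents that add atoms: none
Why: Mild acetal hydrolysis frees the 2β,3β-diol without base, so there is no C3 epimerisation, and without strong acid, so the 16-ene does not migrate.

## Compound list
1 | gibberellic acid (GA3) | C=C1C[C@]23C[C@@]1(O)CC[C@H]2[C@@]12C=C[C@H](O)[C@@](C)(C(=O)O1)[C@H]2[C@@H]3C(=O)O | starting material
2 | GA3 2-(trimethylsilyl)ethyl (TMSE) ester | C=C1C[C@]23C[C@@]1(O)CC[C@H]2[C@@]12C=C[C@H](O)[C@@](C)(C(=O)O1)[C@H]2[C@@H]3C(=O)OCC[Si](C)(C)C | intermediate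
3 | 1β-chloro-GA5 TMSE ester (1β-Cl, 2-ene, 13-OH, 16-ene) | C=C1C[C@]23C[C@@]1(O)CC[C@H]2[C@@]12[C@H](Cl)C=C[C@@](C)(C(=O)O1)[C@H]2[C@@H]3C(=O)OCC[Si](C)(C)C | intermediate
4 | GA5 TMSE ester (2-ene, 13-OH, 16-ene) | C=C1C[C@]23C[C@@]1(O)CC[C@H]2[C@@]12CC=C[C@@](C)(C(=O)O1)[C@H]2[C@@H]3C(=O)OCC[Si](C)(C)C | intermediate
5 | GA8 TMSE ester (2β,3β,13-triol, 16-ene) | C=C1C[C@]23C[C@@]1(O)CC[C@H]2[C@@]12C[C@H](O)[C@H](O)[C@@](C)(C(=O)O1)[C@H]2[C@@H]3C(=O)OCC[Si](C)(C)C | intermediate
6 | GA8 TMSE ester 2β,3β-acetonide | C=C1C[C@]23C[C@@]1(O)CC[C@H]2[C@@]12C[C@@H]4OC(C)(C)O[C@@H]4[C@@](C)(C(=O)O1)[C@H]2[C@@H]3C(=O)OCC[Si](C)(C)C | intermediate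
7 | 16-oxo-17-nor derivative of 6 (13-hydroxy 16-ketone) | O=C1C[C@]23C[C@@]1(O)CC[C@H]2[C@@]12C[C@@H]4OC(C)(C)O[C@@H]4[C@@](C)(C(=O)O1)[C@H]2[C@@H]3C(=O)OCC[Si](C)(C)C | intermediate
8 | 17-nor-13,16β-diol (endo 16-OH) of the GA8 acetonide TMSE ester | O[C@H]1C[C@]23C[C@@]1(O)CC[C@H]2[C@@]12C[C@@H]4OC(C)(C)O[C@@H]4[C@@](C)(C(=O)O1)[C@H]2[C@@H]3C(=O)OCC[Si](C)(C)C | intermediate
9 | 13,16-seco-17-nor keto aldehyde (C13 ketone in ring C, C8–CH2–CHO) | O=CC[C@]23CC(=O)CC[C@H]2[C@@]12C[C@@H]4OC(C)(C)O[C@@H]4[C@@](C)(C(=O)O1)[C@H]2[C@@H]3C(=O)OCC[Si](C)(C)C | intermediate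
10 | 13,16-seco keto alkyne (C13 ketone, C8-propargyl = C15–C16≡C17) | C#CC[C@]23CC(=O)CC[C@H]2[C@@]12C[C@@H]4OC(C)(C)O[C@@H]4[C@@](C)(C(=O)O1)[C@H]2[C@@H]3C(=O)OCC[Si](C)(C)C | intermediate
11 | Δ12(13) triethylsilyl enol ether of 10 | C#CC[C@]23CC(O[Si](CC)(CC)CC)=CC[C@H]2[C@@]12C[C@@H]4OC(C)(C)O[C@@H]4[C@@](C)(C(=O)O1)[C@H]2[C@@H]3C(=O)OCC[Si](C)(C)C | intermediate
12 | 12β-triethylsilyloxy 13-ketone | C#CC[C@]23CC(=O)[C@H](O[Si](CC)(CC)CC)C[C@H]2[C@@]12C[C@@H]4OC(C)(C)O[C@@H]4[C@@](C)(C(=O)O1)[C@H]2[C@@H]3C(=O)OCC[Si](C)(C)C | intermediate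
13 | 12β-triethylsilyloxy 13β-alcohol | C#CC[C@]23C[C@H](O)[C@H](O[Si](CC)(CC)CC)C[C@H]2[C@@]12C[C@@H]4OC(C)(C)O[C@@H]4[C@@](C)(C(=O)O1)[C@H]2[C@@H]3C(=O)OCC[Si](C)(C)C | intermediate
14 | 13β-O-(imidazol-1-ylthiocarbonyl) derivative of 13 | C#CC[C@]23C[C@H](OC(=S)n5ccnc5)[C@H](O[Si](CC)(CC)CC)C[C@H]2[C@@]12C[C@@H]4OC(C)(C)O[C@@H]4[C@@](C)(C(=O)O1)[C@H]2[C@@H]3C(=O)OCC[Si](C)(C)C | intermediate
15 | 12-epi-GA49 12-O-TES ether 2,3-acetonide TMSE ester | C=C1C[C@]23C[C@H]1[C@H](O[Si](CC)(CC)CC)C[C@H]2[C@@]12C[C@@H]4OC(C)(C)O[C@@H]4[C@@](C)(C(=O)O1)[C@H]2[C@@H]3C(=O)OCC[Si](C)(C)C | intermediate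
16 | 12-epi-GA49 2,3-acetonide (12β-OH, free 7-acid) | C=C1C[C@]23C[C@H]1[C@H](O)C[C@H]2[C@@]12C[C@@H]4OC(C)(C)O[C@@H]4[C@@](C)(C(=O)O1)[C@H]2[C@@H]3C(=O)O | intermediate
17 | 12-oxo-GA34 2,3-acetonide (free 7-acid) | C=C1C[C@]23C[C@H]1C(=O)C[C@H]2[C@@]12C[C@@H]4OC(C)(C)O[C@@H]4[C@@](C)(C(=O)O1)[C@H]2[C@@H]3C(=O)O | intermediate
18 | GA49 2,3-acetonide (12α-OH) | C=C1C[C@]23C[C@H]1[C@@H](O)C[C@H]2[C@@]12C[C@@H]4OC(C)(C)O[C@@H]4[C@@](C)(C(=O)O1)[C@H]2[C@@H]3C(=O)O | intermediate
19 | GA49 (12α-hydroxy-GA34; 2β,3β,12α-triol, 19,10-lactone, 16-ene, free 7-acid) | C=C1C[C@]23C[C@H]1[C@@H](O)C[C@H]2[C@@]12C[C@H](O)[C@H](O)[C@@](C)(C(=O)O1)[C@H]2[C@@H]3C(=O)O | target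

## Step count and risks
Total step count: 16. Longest linear sequence: 16 (fully linear from GA3).

Step 4 (OsO4 must choose the 2-ene over the 16-ene). The fallback sets out from 2 and comes back at 8; it removes the 16-ene before the A-ring alkene exists. Ozonolysis of 2 (O3, CH2Cl2–pyridine, −78 °C; Me2S) spares the electron-poor 1-ene and gives GA3 16-norketone TMSE ester F1. Appel SN2' chlorination gives 1β-chloro-2-ene norketone F2, and Bu3SnH gives 2-ene norketone F3. OsO4/NMO then meets a single alkene and gives 2β,3β-diol norketone F4. Acetonide formation gives 7, this time isolated, and NaBH4 gives 8.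

Step 9 (enolisation next to a terminal alkyne, and the fate of the silyl group). The fallback sets out from 10 and comes back at 12; it uses enamine catalysis instead of enolate chemistry. Nitrosobenzene and L-proline (DMSO, rt) aminoxylate the less hindered α-carbon. The (R) sense that this catalyst imposes is the 12β configuration here, so the product is 12β-(N-phenylaminooxy) ketone F5. Zn/AcOH cleaves the N–O bond to give 12β-hydroxy ketone F6, and Et3SiCl/imidazole gives 12.

Step 12 (bridging 5-exo-dig closure against direct reduction or hydrostannation). The fallback sets out from 12 and comes back at 15; it closes ring D with a ketyl and removes the extra oxygen afterwards. SmI2/HMPA/t-BuOH (THF, 0 °C) adds the C13 ketyl to the alkyne. The equatorial 12β-silyloxy group lies near the nodal plane of the ketyl, so its reductive loss is slow, and the product is 13-hydroxy-12β-triethylsilyloxy tetracycle F7. MeO2CCOCl/DMAP gives 13-O-methyl oxalate F8. Bu3SnH/AIBN (PhMe, 110 °C) replaces the bridgehead oxalate by hydrogen and gives 15.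

## Further compounds
F1 | step 4 | GA3 16-norketone TMSE ester | O=C1C[C@]23C[C@@]1(O)CC[C@H]2[C@@]12C=C[C@H](O)[C@@](C)(C(=O)O1)[C@H]2[C@@H]3C(=O)OCC[Si](C)(C)C
F2 | step 4 | 1β-chloro-2-ene norketone | O=C1C[C@]23C[C@@]1(O)CC[C@H]2[C@@]12[C@H](Cl)C=C[C@@](C)(C(=O)O1)[C@H]2[C@@H]3C(=O)OCC[Si](C)(C)C
F3 | step 4 | 2-ene norketone | O=C1C[C@]23C[C@@]1(O)CC[C@H]2[C@@]12CC=C[C@@](C)(C(=O)O1)[C@H]2[C@@H]3C(=O)OCC[Si](C)(C)C
F4 | step 4 | 2β,3β-diol norketone | O=C1C[C@]23C[C@@]1(O)CC[C@H]2[C@@]12C[C@H](O)[C@H](O)[C@@](C)(C(=O)O1)[C@H]2[C@@H]3C(=O)OCC[Si](C)(C)C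
F5 | step 9 | 12β-(N-phenylaminooxy) ketone | C#CC[C@]23CC(=O)[C@H](ONc5ccccc5)C[C@H]2[C@@]12C[C@@H]4OC(C)(C)O[C@@H]4[C@@](C)(C(=O)O1)[C@H]2[C@@H]3C(=O)OCC[Si](C)(C)C
F6 | step 9 | 12β-hydroxy ketone | C#CC[C@]23CC(=O)[C@H](O)C[C@H]2[C@@]12C[C@@H]4OC(C)(C)O[C@@H]4[C@@](C)(C(=O)O1)[C@H]2[C@@H]3C(=O)OCC[Si](C)(C)C
F7 | step 12 | 13-hydroxy-12β-triethylsilyloxy tetracycle | C=C1C[C@]23C[C@@]1(O)[C@H](O[Si](CC)(CC)CC)C[C@H]2[C@@]12C[C@@H]4OC(C)(C)O[C@@H]4[C@@](C)(C(=O)O1)[C@H]2[C@@H]3C(=O)OCC[Si](C)(C)C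
F8 | step 12 | 13-O-methyl oxalate | C=C1C[C@]23C[C@@]1(OC(=O)C(=O)OC)[C@H](O[Si](CC)(CC)CC)C[C@H]2[C@@]12C[C@@H]4OC(C)(C)O[C@@H]4[C@@](C)(C(=O)O1)[C@H]2[C@@H]3C(=O)OCC[Si](C)(C)C
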